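## Retrosynthetic overview

- Target 15 ← bis-silyl ether 14 (fluoride) ← diol 12 (oxirane closed by displacement at C6 by the C4 oxygen) ← hydroxy acid 11 (borane reduction).
- The spiro carbon C4 is a ring carbon that carries an oxygen and, outside the five-membered ring, the single carbon C6. C1–C5 plus C6 are therefore read as the six carbons of a quinone-derived cyclohex-5-ene-1,2,4-trione, and the C4–C5 bond is disconnected as a benzilic acid ring contraction of trione 9 to acid 11.
- Trione 9 ← hydroxyquinone 6 by enantioselective C-methoxylation (sets C5) ← symmetric dimethoxyquinone 5 (mono-hydrolysis) ← double Suzuki coupling of dibromoquinone 2 (from bromanil 1) with boronate 4.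
- Ring order: the two benzene rings and the quinone ring are bought; the cyclopentenone arises from the quinone ring by contraction (step 7); the oxirane is closed last (step 9). The phenols are carried as triisopropylsilyl ethers, which tolerate the basic steps better than tert-butyldimethylsilyl ethers.

Key step: step 7

Remark: the cyclopentenone is numbered C1 (C=O), C2 (OMe), C3 (aryl), C4 (spiro carbon), C5 (OMe, aryl), with C6 the oxirane CH2. Iodane 8 is used as the enantiomer that delivers the methoxyl to the face that gives (S)-9; a test run shows the sense, and either antipode of 7 is oxidised in the same way.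

## Route

Step 1
Reactants: 1 bromanil
Product: 2 2,5-dibromo-3,6-dimethoxy-1,4-benzoquinone
Conditions: NaOMe (2.05 equiv), MeOH, 0 °C → rt
Reagents that add atoms: sodium methoxide, [Na+].[O-]C
Why: Two-fold addition–elimination (vinylogous acyl substitution) of methoxide on the tetrahaloquinone, in which the first methoxyl deactivates its own enone so that the second should enter at the opposite position and give the 2,5-dibromo-3,6-dimethoxy pattern.

Step 2
Reactants: 3 4-(4,4,5,5-tetramethyl-1,3,2-dioxaborolan-2-yl)phenol
Product: 4 triisopropyl[4-(4,4,5,5-tetramethyl-1,3,2-dioxaborolan-2-yl)phenoxy]silane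
Conditions: iPr3SiCl, imidazole, DMF, rt
Reagents that add atoms: triisopropylsilyl chloride, CC(C)[Si](Cl)(C(C)C)C(C)C
Why: Standard imidazole-promoted silylation of a phenol that leaves the pinacol boronate alone; the triisopropylsilyl ether is chosen because it resists the phosphate, hydroxide and bicarbonate steps ahead far better than a tert-butyldimethylsilyl ether and still falls to fluoride.

Step 3
Reactants: 2 2,5-dibromo-3,6-dimethoxy-1,4-benzoquinone; 4 triisopropyl[4-(4,4,5,5-tetramethyl-1,3,2-dioxaborolan-2-yl)phenoxy]silane (2.3 equiv)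
Product: 5 2,5-dimethoxy-3,6-bis[4-(triisopropylsilyloxy)phenyl]-1,4-benzoquinone
Conditions: PdCl2(dppf) (5 mol %; dppf = 1,1'-bis(diphenylphosphino)ferrocene), K3PO4, 1,4-dioxane/H2O (10:1), 80 °C
Reagents that add atoms: none
Why: Double Suzuki–Miyaura coupling at the two C–Br bonds, which as β-bromo enone positions add readily to zerovalent palladium, while the small amount of water and the chelating phosphine limit hydrolysis of the vinylogous esters and phosphine addition to the quinone.

Step 4
Reactants: 5 2,5-dimethoxy-3,6-bis[4-(triisopropylsilyloxy)phenyl]-1,4-benzoquinone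
Product: 6 2-hydroxy-5-methoxy-3,6-bis[4-(triisopropylsilyloxy)phenyl]-1,4-benzoquinone
Conditions: LiOH·H2O (1.05 equiv), THF/H2O, 0 °C; then 1 M HCl to pH 3
Reagents that add atoms: lithium hydroxide, [Li+].[OH-]
Why: Saponification of one vinylogous methyl ester by addition–elimination, in which the single equivalent of hydroxide is used up by the acidic hydroxyquinone and the resulting quinonolate anion resists a second attack, so the reaction should stop at the mono-methyl ether (the two methoxyls are equivalent by symmetry).

Step 5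
Reactants: 7 2,2'-[(2-iodo-1,3-phenylene)bis(oxy)]bis[N-(2,4,6-trimethylphenyl)propanamide]
Product: 8 [2,6-bis(1-(mesitylcarbamoyl)ethoxy)phenyl]-λ3-iodanediyl diacetate
Conditions: CH3CO3H (ca. 35 % in AcOH), AcOH/CH2Cl2, rt; evaporate, triturate
Reagents that add atoms: peracetic acid, CC(=O)OO; acetic acid, CC(=O)O
Why: Peracid oxidation of an aryl iodide in acetic acid is the standard preparation of (diacetoxyiodo)arenes, and doing it apart from the substrate keeps peracid away from the 1,2-dione made in step 6.

Step 6
Reactants: 6 2-hydroxy-5-methoxy-3,6-bis[4-(triisopropylsilyloxy)phenyl]-1,4-benzoquinone; 8 [2,6-bis(1-(mesitylcarbamoyl)ethoxy)phenyl]-λ3-iodanediyl diacetate (1.1 equiv, enantiomer giving the (S) trione)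
Product: 9 (3S)-3,5-dimethoxy-3,6-bis[4-(triisopropylsilyloxy)phenyl]cyclohex-5-ene-1,2,4-trione
Conditions: CH2Cl2/MeOH (4:1), −40 °C → −20 °C
Reagents that add atoms: methanol, CO
Why: Proposed new method: ligand exchange places the enol oxygen of 6 on trivalent iodine, methanol then attacks the aryl-bearing enol carbon with loss of iodoarene 7 (SN2'-type reductive displacement), and the two lactamide arms of the C2-symmetric iodane should shield one face of the enolate so that the methoxyl enters to give the (S) quaternary centre, the later C5; the closest known reactions are the trivalent-iodine α-alkoxylation of enolised 1,3-dicarbonyl compounds in alcohols and the chiral-iodane alkoxylative or hydroxylative dearomatisation of phenols, neither of which has been shown for a hydroxyquinone.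

Step 7
Reactants: 9 (3S)-3,5-dimethoxy-3,6-bis[4-(triisopropylsilyloxy)phenyl]cyclohex-5-ene-1,2,4-trione
Product: 11 (1S,5R)-1-hydroxy-3,5-dimethoxy-4-oxo-2,5-bis[4-(triisopropylsilyloxy)phenyl]cyclopent-2-ene-1-carboxylic acid, via trione hydrate 10 (not isolated)
Conditions: NaHCO3 (2 equiv), THF/H2O (1:1), 0 °C → rt; then 1 M HCl to pH 3 at 0 °C, extract cold, use at once
Reagents that add atoms: water, O
Why: Water adds to the trione carbonyl next to the quaternary carbon (the only one of the three that is neither a vinylogous ester nor an enone carbonyl) to give hydrate 10, and in its monoanion the quaternary carbon shifts to the neighbouring carbonyl carbon through a three-centre transition state, which makes the C4–C5 bond and turns the hydrated carbon into the carboxylate on C4, the later C6. This is a benzilic acid rearrangement with six-to-five ring contraction, the reaction type known for cyclic 1,2-diones and for the first stage of the Hooker oxidation of 3-substituted 2-hydroxy-1,4-quinones. The cyclopentenone is closed by the 1,2-shift itself, a ring contraction and not an exo or endo cyclisation. C5 migrates with retention, and it controls the new centre C4: the carbon that becomes the carboxyl group has to leave the ring plane and should do so on the side of C5 that carries the methoxyl rather than the bulkier aryl ring, which leaves the C4 oxygen cis to that aryl ring. The step needs the concerted shift to beat retro-Claisen scission of the same C–C bond, which would open the ring and flatten C5; the doubly flanked carbonyl is electrophilic enough for bicarbonate at 0 °C, the shift is geometrically pre-set, and attack at the other dione carbonyl would give the same acid by shift of the sp2 carbon without touching C5. The carboxylate cannot revert, so the contraction is irreversible.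

Step 8
Reactants: 11 (1S,5R)-1-hydroxy-3,5-dimethoxy-4-oxo-2,5-bis[4-(triisopropylsilyloxy)phenyl]cyclopent-2-ene-1-carboxylic acid
Product: 12 (4R,5R)-4-hydroxy-4-(hydroxymethyl)-2,5-dimethoxy-3,5-bis[4-(triisopropylsilyloxy)phenyl]cyclopent-2-en-1-one
Conditions: BH3·SMe2 (2 equiv), THF, 0 °C; MeOH quench
Reagents that add atoms: none
Why: Borane reduces a carboxylic acid through its acyloxyborane (here a cyclic one with the α-hydroxyl) faster than a ketone, so a limited amount at 0 °C should take the acid to the primary alcohol and leave the hindered conjugated C1 ketone, the tetrasubstituted enol ether and the silyl ethers untouched, with no stereocentre involved.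

Step 9
Reactants: 12 (4R,5R)-4-hydroxy-4-(hydroxymethyl)-2,5-dimethoxy-3,5-bis[4-(triisopropylsilyloxy)phenyl]cyclopent-2-en-1-one
Product: 14 (3R,4R)-4,6-dimethoxy-4,7-bis[4-(triisopropylsilyloxy)phenyl]-1-oxaspiro[2.4]hept-6-en-5-one, via primary tosylate 13 (not isolated)
Conditions: TsCl (1.2 equiv), Et3N, Bu2SnO (5 mol %), CH2Cl2, 0 °C → rt; then DBU, rt
Reagents that add atoms: p-toluenesulfonyl chloride, Cc1ccc(cc1)S(Cl)(=O)=O (its sulfonyl group is in 13 and is lost again on closure to 14)
Why: Tin-catalysed sulfonylation through the stannylene acetal picks the primary hydroxyl of the 1,2-diol (the tertiary one cannot be sulfonylated), and DBU then closes the oxirane by intramolecular Williamson displacement (3-exo-tet) at C6, so C4 keeps its configuration and its oxygen stays cis to the C5 aryl group.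

Step 10
Reactants: 14 (3R,4R)-4,6-dimethoxy-4,7-bis[4-(triisopropylsilyloxy)phenyl]-1-oxaspiro[2.4]hept-6-en-5-one
Product: 15 (3R,4R)-4,7-bis(4-hydroxyphenyl)-4,6-dimethoxy-1-oxaspiro[2.4]hept-6-en-5-one (CNP0504072.1)
Conditions: Bu4NF (2.5 equiv), AcOH (3 equiv), THF, 0 °C
Reagents that add atoms: none
Why: Fluoride cleaves aryl silyl ethers quickly, and the acetic acid buffer protonates each phenoxide at once so that the oxirane and the enone should not be exposed to base.

## Compound list

1 | bromanil (2,3,5,6-tetrabromo-1,4-benzoquinone) | O=C1C(Br)=C(Br)C(=O)C(Br)=C1Br | starting material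
2 | 2,5-dibromo-3,6-dimethoxy-1,4-benzoquinone | COC1=C(Br)C(=O)C(OC)=C(Br)C1=O | intermediate
3 | 4-(4,4,5,5-tetramethyl-1,3,2-dioxaborolan-2-yl)phenol | CC1(C)OB(OC1(C)C)c1ccc(O)cc1 | starting material
4 | triisopropyl[4-(4,4,5,5-tetramethyl-1,3,2-dioxaborolan-2-yl)phenoxy]silane | CC(C)[Si](Oc1ccc(cc1)B1OC(C)(C)C(C)(C)O1)(C(C)C)C(C)C | intermediate
5 | 2,5-dimethoxy-3,6-bis[4-(triisopropylsilyloxy)phenyl]-1,4-benzoquinone | COC1=C(c2ccc(O[Si](C(C)C)(C(C)C)C(C)C)cc2)C(=O)C(OC)=C(c2ccc(O[Si](C(C)C)(C(C)C)C(C)C)cc2)C1=O | intermediate
6 | 2-hydroxy-5-methoxy-3,6-bis[4-(triisopropylsilyloxy)phenyl]-1,4-benzoquinone | COC1=C(c2ccc(O[Si](C(C)C)(C(C)C)C(C)C)cc2)C(=O)C(O)=C(c2ccc(O[Si](C(C)C)(C(C)C)C(C)C)cc2)C1=O | intermediate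
7 | 2,2'-[(2-iodo-1,3-phenylene)bis(oxy)]bis[N-(2,4,6-trimethylphenyl)propanamide] (C2-symmetric, one enantiomer; stereocentres of 7 and 8 left unspecified in the SMILES) | CC(Oc1cccc(OC(C)C(=O)Nc2c(C)cc(C)cc2C)c1I)C(=O)Nc1c(C)cc(C)cc1C | starting material
8 | [2,6-bis(1-(mesitylcarbamoyl)ethoxy)phenyl]-λ3-iodanediyl diacetate | CC(Oc1cccc(OC(C)C(=O)Nc2c(C)cc(C)cc2C)c1I(OC(C)=O)OC(C)=O)C(=O)Nc1c(C)cc(C)cc1C | intermediate
9 | (3S)-3,5-dimethoxy-3,6-bis[4-(triisopropylsilyloxy)phenyl]cyclohex-5-ene-1,2,4-trione (key-step precursor) | COC1=C(c2ccc(O[Si](C(C)C)(C(C)C)C(C)C)cc2)C(=O)C(=O)[C@](OC)(c2ccc(O[Si](C(C)C)(C(C)C)C(C)C)cc2)C1=O | intermediate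
10 | hydrate of 9: gem-diol at the carbonyl carbon next to the quaternary centre, that centre unchanged (not isolated) | COC1=C(c2ccc(O[Si](C(C)C)(C(C)C)C(C)C)cc2)C(=O)C(O)(O)[C@](OC)(c2ccc(O[Si](C(C)C)(C(C)C)C(C)C)cc2)C1=O | intermediate
11 | (1S,5R)-1-hydroxy-3,5-dimethoxy-4-oxo-2,5-bis[4-(triisopropylsilyloxy)phenyl]cyclopent-2-ene-1-carboxylic acid; hydroxyl cis to the C5 aryl group (key-step product) | COC1=C(c2ccc(O[Si](C(C)C)(C(C)C)C(C)C)cc2)[C@@](O)(C(=O)O)[C@](OC)(c2ccc(O[Si](C(C)C)(C(C)C)C(C)C)cc2)C1=O | intermediate
12 | (4R,5R)-4-hydroxy-4-(hydroxymethyl)-2,5-dimethoxy-3,5-bis[4-(triisopropylsilyloxy)phenyl]cyclopent-2-en-1-one | COC1=C(c2ccc(O[Si](C(C)C)(C(C)C)C(C)C)cc2)[C@@](O)(CO)[C@](OC)(c2ccc(O[Si](C(C)C)(C(C)C)C(C)C)cc2)C1=O | intermediate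
13 | primary p-toluenesulfonate of 12, (4R,5R) (not isolated) | COC1=C(c2ccc(O[Si](C(C)C)(C(C)C)C(C)C)cc2)[C@@](O)(COS(=O)(=O)c2ccc(C)cc2)[C@](OC)(c2ccc(O[Si](C(C)C)(C(C)C)C(C)C)cc2)C1=O | intermediate
14 | (3R,4R)-4,6-dimethoxy-4,7-bis[4-(triisopropylsilyloxy)phenyl]-1-oxaspiro[2.4]hept-6-en-5-one | COC1=C(c2ccc(O[Si](C(C)C)(C(C)C)C(C)C)cc2)[C@@]2(CO2)[C@](OC)(c2ccc(O[Si](C(C)C)(C(C)C)C(C)C)cc2)C1=O | intermediate
15 | (3R,4R)-4,7-bis(4-hydroxyphenyl)-4,6-dimethoxy-1-oxaspiro[2.4]hept-6-en-5-one; oxirane oxygen cis to the C5 aryl group | COC1=C(c2ccc(O)cc2)[C@@]2(CO2)[C@](OC)(c2ccc(O)cc2)C1=O | target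

## Step count

Total: 10 steps. Longest linear sequence: 8 steps (1, 3, 4, 6, 7, 8, 9, 10); steps 2 and 5 are side branches.

## Steps most likely to fail

**Step 6** (the one step flagged as a new method). What may go wrong: weak enantiofacial discrimination when methanol attacks the iodane-bound enolate, or a racemic background pathway. Fallback with known chemistry: from 6, oxidation with PhI(OAc)2 in MeOH/CH2Cl2 at 0 °C, the established trivalent-iodine α-alkoxylation of enolised 1,3-dicarbonyl compounds, should give the racemic trione F1. Preparative chromatography on a chiral stationary phase (amylose tris(3,5-dimethylphenylcarbamate), aprotic eluent) then delivers the (S)-enantiomer, which is 9, where the route is rejoined.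

**Step 7.** What may go wrong: heterolysis of the bond between the hydrated carbon and the quaternary carbon (retro-Claisen opening) competing with the concerted shift, which would lower the yield and erode the configuration at C5; or the carboxyl carbon leaving on the aryl face. Fallback: from 9, the contraction is run on purpose under equilibrating conditions (aqueous K2CO3, THF, rt). The ring-opened keto acid F2 should reclose by intramolecular aldol addition, and retro-aldol/aldol exchange should funnel the material into the more stable diastereomer with the carboxyl group trans to the C5 aryl ring. This gives up C5, so 11 forms together with ent-11 F3. Crystallisation of the (S)-1-phenylethylammonium salt of 11 F4 (or of the salt with the antipodal amine, whichever pair is less soluble), followed by cold dilute HCl, returns 11.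

**Step 9.** What may go wrong: retro-aldol opening of the C4 alkoxide (a β-hydroxy ketone) under base competing with ring closure, which would cleave the ring or scramble C4 and C5; or sluggish sulfonylation of the neopentyl-type CH2OH. Fallback: from 12, Mitsunobu cyclodehydration (PPh3, diisopropyl azodicarboxylate, toluene, rt) activates the primary hydroxyl as its oxyphosphonium ion and lets the neutral tertiary hydroxyl displace it, giving 14 directly without any alkoxide; this fallback makes no compound outside the list (F0).

## Further compounds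

F1 | step 6 | racemic 3,5-dimethoxy-3,6-bis[4-(triisopropylsilyloxy)phenyl]cyclohex-5-ene-1,2,4-trione | COC1=C(c2ccc(O[Si](C(C)C)(C(C)C)C(C)C)cc2)C(=O)C(=O)C(OC)(c2ccc(O[Si](C(C)C)(C(C)C)C(C)C)cc2)C1=O
F2 | step 7 | (3E)-4,6-dimethoxy-2,5-dioxo-3,6-bis[4-(triisopropylsilyloxy)phenyl]hex-3-enoic acid (racemic at C6, not isolated) | OC(=O)C(=O)/C(c1ccc(O[Si](C(C)C)(C(C)C)C(C)C)cc1)=C(OC)\C(=O)C(OC)c1ccc(O[Si](C(C)C)(C(C)C)C(C)C)cc1
F3 | step 7 | ent-11, (1R,5S)-1-hydroxy-3,5-dimethoxy-4-oxo-2,5-bis[4-(triisopropylsilyloxy)phenyl]cyclopent-2-ene-1-carboxylic acid | COC1=C(c2ccc(O[Si](C(C)C)(C(C)C)C(C)C)cc2)[C@](O)(C(=O)O)[C@@](OC)(c2ccc(O[Si](C(C)C)(C(C)C)C(C)C)cc2)C1=O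
F4 | step 7 | (S)-1-phenylethylammonium salt of 11 | COC1=C(c2ccc(O[Si](C(C)C)(C(C)C)C(C)C)cc2)[C@@](O)(C(=O)[O-])[C@](OC)(c2ccc(O[Si](C(C)C)(C(C)C)C(C)C)cc2)C1=O.C[C@H]([NH3+])c1ccccc1
F0 | step 9 | none | none
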